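**Retrosynthetic overview**

1. Feature: ring A (C4a, C5, C6, C7, C8, C8a) is a fully substituted acylphloroglucinol with oxygen on C5, C7 and C8a (O1), OMe on the carbons between them (C6, C8) and the acyl carbon C4 on C4a. It maps onto a C4a–C5–C6 ketide unit plus a methoxymalonyl unit C7–C8–C8a, and is symmetric about the C4a···C7 axis until ring C closes.
2. Last moves: the O2′/O5′ benzyl ethers come off (18 from 17); ring C is closed at O1–C2 by oxidative cyclisation of α-methoxychalcone 15, either ortho-hydroxyl giving the same flavone.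
3. Key disconnection: ring A of 15 by [3+3] benzannulation, C6–C7 by C-acylation and C4a–C8a by Claisen closure, between diketone 7 (activated as bis(silyl enol ether) 9) and methoxymalonyl half-ester chloride 12 (from dimethyl methoxymalonate 10).
4. Diketone 7 comes from ester 5 and methoxyacetone (Claisen); 5 from aldehyde 3 by Horner–Wadsworth–Emmons olefination (brings in C2, C3–OMe, C4); 3 from 2-methoxyhydroquinone by benzylation and formylation.
5. Ring order: B (purchased) → A (step 8) → C (step 9).

Key step: step 8

Remark: the target has no stereocentre, so no enantioselective step is needed; the Z enol-ether geometry carried from 5 to 15 is erased when ring C forms.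
Remark: a lithium or magnesium dianion of 7 would be protonated by the acidic C–H of dimethyl methoxymalonate before it could be acylated, so the dinucleophile is used as its neutral bis(silyl enol ether) and the C3 unit as its half-ester chloride.

**Route**

Step 1
Reactants: 1 2-methoxyhydroquinone
Product: 2 1,4-bis(benzyloxy)-2-methoxybenzene
Conditions: BnBr, K2CO3, DMF, 60 °C (N2)
Reagents that add atoms: benzyl bromide, BrCc1ccccc1
Why: Williamson etherification of both phenols should be clean because there is no other nucleophilic site, and nitrogen keeps the hydroquinone from air oxidation under base.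

Step 2
Reactants: 2 1,4-bis(benzyloxy)-2-methoxybenzene
Product: 3 2,5-bis(benzyloxy)-4-methoxybenzaldehyde
Conditions: POCl3, DMF, 0 → 70 °C; aq. NaOAc
Reagents that add atoms: N,N-dimethylformamide, CN(C)C=O; water, O
Why: Vilsmeier–Haack formylation should go at the one position para to the methoxy group and ortho to a benzyloxy group, the site at which 1,2,4-trialkoxybenzenes are formylated, and benzyl aryl ethers tolerate the conditions.

Step 3
Reactants: 3 2,5-bis(benzyloxy)-4-methoxybenzaldehyde; 4 methyl 2-(dimethoxyphosphoryl)-2-methoxyacetate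
Product: 5 methyl (2Z)-3-[2,5-bis(benzyloxy)-4-methoxyphenyl]-2-methoxyprop-2-enoate
Conditions: NaH, THF, 0 °C → rt
Reagents that add atoms: none
Why: Horner–Wadsworth–Emmons olefination with the stabilised α-methoxyphosphonate should give the trisubstituted enol ether with aryl trans to the ester (Z), the thermodynamically preferred geometry, which is not critical because it is erased when ring C forms.

Step 4
Reactants: 5 methyl (2Z)-3-[2,5-bis(benzyloxy)-4-methoxyphenyl]-2-methoxyprop-2-enoate; 6 methoxyacetone
Product: 7 (1Z)-1-[2,5-bis(benzyloxy)-4-methoxyphenyl]-2,6-dimethoxyhex-1-ene-3,5-dione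
Conditions: NaH, cat. MeOH, THF, 0 → 50 °C (6 added slowly); AcOH
Reagents that add atoms: none
Why: Crossed Claisen condensation of the non-enolisable ester 5 with the sodium enolate of methoxyacetone should acylate the methyl carbon, as base-mediated acylations of methyl alkyl ketones do, because only that regioisomer ends as an unsubstituted, fully delocalised β-diketonate that drives the equilibrium.

Step 5
Reactants: 7 (1Z)-1-[2,5-bis(benzyloxy)-4-methoxyphenyl]-2,6-dimethoxyhex-1-ene-3,5-dione
Product: 9 (1Z)-1-[2,5-bis(benzyloxy)-4-methoxyphenyl]-2,6-dimethoxy-3,5-bis[(trimethylsilyl)oxy]hexa-1,3,5-triene, via mono-silyl enol ether 8 (not isolated)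
Conditions: TMSOTf, Et3N, Et2O, 0 °C → rt; decant, concentrate (used crude)
Reagents that add atoms: trimethylsilyl trifluoromethanesulfonate, C[Si](C)(C)OS(=O)(=O)C(F)(F)F
Why: Enol silylation with silyl triflate/amine, known for 1,3-diketones, should silylate the enolised diketone and then the second carbonyl with loss of a proton from C6, the only remaining α-carbon that carries hydrogen, giving the 1,3-bis(silyloxy)diene in which C6 is the vinylogous nucleophilic terminus.

Step 6
Reactants: 10 dimethyl 2-methoxymalonate
Product: 11 potassium 2,3-dimethoxy-3-oxopropanoate (potassium methyl 2-methoxymalonate)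
Conditions: KOH (1.0 equiv), MeOH, 0 °C → rt; Et2O, filter
Reagents that add atoms: potassium hydroxide, [K+].[OH-]
Why: Mono-saponification of a malonate diester with one equivalent of KOH should stop at the half-ester salt, since the carboxylate deactivates the remaining ester toward hydroxide and the salt separates.

Step 7
Reactants: 11 potassium 2,3-dimethoxy-3-oxopropanoate
Product: 12 methyl 3-chloro-2-methoxy-3-oxopropanoate
Conditions: (COCl)2, cat. DMF, CH2Cl2, 0 °C → rt; filter, concentrate (used at once)
Reagents that add atoms: oxalyl chloride, O=C(Cl)C(Cl)=O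
Why: Conversion of the carboxylate into the acid chloride with oxalyl chloride and catalytic DMF (Vilsmeier-type activation) should work as for other malonic half-esters, and with no base present the chloride is not dehydrochlorinated to a ketene.

Step 8
Reactants: 9 (1Z)-1-[2,5-bis(benzyloxy)-4-methoxyphenyl]-2,6-dimethoxy-3,5-bis[(trimethylsilyl)oxy]hexa-1,3,5-triene; 12 methyl 3-chloro-2-methoxy-3-oxopropanoate
Product: 15 (2Z)-3-[2,5-bis(benzyloxy)-4-methoxyphenyl]-2-methoxy-1-(2,4,6-trihydroxy-3,5-dimethoxyphenyl)prop-2-en-1-one, via silylated triketo ester 13 (not isolated), via triketo ester 14 (not isolated)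
Conditions: CH2Cl2, −78 → 20 °C; evaporate; Mg(OMe)2, MeOH, 65 °C (Ar); 1 M HCl, 0 °C
Reagents that add atoms: none
Why: Proposed new method: the methoxy-bearing terminal carbon C6 of 9, activated directly and vinylogously by the two silyloxy groups, should attack acid chloride 12 in a base-free C-acylation (C6–C7), chloride removing one silyl group to give 13, so that the acidic malonyl C–H never meets a carbanion; methanolic Mg(OMe)2 then cleaves the remaining silyl enol ether and holds triketo ester 14 as a magnesium chelate, whose central C4a enolate attacks the methyl ester (C4a–C8a), and the resulting 2-acylcyclohexane-1,3,5-trione tautomerises to the phloroglucinol without change of oxidation level. The closest known reaction types are the terminal C-acylation of 1,3-bis(silyl enol ethers) by acid chlorides, malonyl half-ester chlorides included, and the magnesium methoxide Claisen cyclisation of 3,5,7-triketo esters to acylphloroglucinols; neither has been run with methoxy groups on both flanking carbons or joined into one benzannulation. Ring A closes in a 6-(enolexo)-exo-trig Claisen mode. No stereocentre remains in 15; the two CH(OMe) centres of 14 form without control and vanish on aromatisation. The step needs terminal rather than central or O-acylation, which the vinylogous activation of C6 in the bis(silyloxy)diene should secure, and Claisen rather than aldol or lactone closure: attack of C8 on the C4 carbonyl would give a quaternary C(OMe)(CO2Me) centre that cannot dehydrate to an arene and so reverts, and the 4-hydroxy-2-pyranone from O-acylation is reopened by methoxide, leaving the aromatic acylphloroglucinol as the sink.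

Step 9
Reactants: 15 (2Z)-3-[2,5-bis(benzyloxy)-4-methoxyphenyl]-2-methoxy-1-(2,4,6-trihydroxy-3,5-dimethoxyphenyl)prop-2-en-1-one
Product: 17 2-[2,5-bis(benzyloxy)-4-methoxyphenyl]-5,7-dihydroxy-3,6,8-trimethoxy-4H-chromen-4-one, via 3-methoxyflavanone 16 (not isolated)
Conditions: I2 (cat.), DMSO, 120 °C
Reagents that add atoms: none
Why: I2–DMSO oxidative cyclisation of a 2′-hydroxychalcone should close O1–C2 by 6-endo oxa-Michael addition through either of the two equivalent ortho-hydroxyls to flavanone 16, which is dehydrogenated by α-iodination and loss of HI while DMSO reoxidises iodide; ring A has no free position to be iodinated and the benzyl ethers are stable.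

Step 10
Reactants: 17 2-[2,5-bis(benzyloxy)-4-methoxyphenyl]-5,7-dihydroxy-3,6,8-trimethoxy-4H-chromen-4-one
Product: 18 5,7,2′,5′-tetrahydroxy-3,6,8,4′-tetramethoxyflavone
Conditions: H2 (1 atm), 10% Pd/C, EtOAc–MeOH, rt (work-up under Ar)
Reagents that add atoms: none
Why: Hydrogenolysis of the two benzyl aryl ethers over Pd/C under neutral conditions should leave the methyl ethers and the 4-pyranone C2=C3 bond untouched, and it frees the air-sensitive methoxyhydroquinone ring B only at the end and without base.

**Compound list**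

1 | 2-methoxyhydroquinone (2-methoxybenzene-1,4-diol) | COc1cc(O)ccc1O | starting material
2 | 1,4-bis(benzyloxy)-2-methoxybenzene | COc1cc(OCc2ccccc2)ccc1OCc1ccccc1 | intermediate
3 | 2,5-bis(benzyloxy)-4-methoxybenzaldehyde | O=Cc1cc(OCc2ccccc2)c(OC)cc1OCc1ccccc1 | intermediate
4 | methyl 2-(dimethoxyphosphoryl)-2-methoxyacetate | COC(=O)C(OC)P(=O)(OC)OC | starting material
5 | methyl (2Z)-3-[2,5-bis(benzyloxy)-4-methoxyphenyl]-2-methoxyprop-2-enoate | CO/C(C(=O)OC)=C\c1cc(OCc2ccccc2)c(OC)cc1OCc1ccccc1 | intermediate
6 | methoxyacetone (1-methoxypropan-2-one) | COCC(C)=O | starting material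
7 | (1Z)-1-[2,5-bis(benzyloxy)-4-methoxyphenyl]-2,6-dimethoxyhex-1-ene-3,5-dione (drawn as diketo tautomer) | CO/C(C(=O)CC(=O)COC)=C\c1cc(OCc2ccccc2)c(OC)cc1OCc1ccccc1 | intermediate
8 | (1Z)-1-[2,5-bis(benzyloxy)-4-methoxyphenyl]-2,6-dimethoxy-3-[(trimethylsilyl)oxy]hexa-1,3-dien-5-one (the 5-silyloxy regioisomer converges to 9; new C=C geometry undefined) | CO/C(=C\c1cc(OCc2ccccc2)c(OC)cc1OCc1ccccc1)C(O[Si](C)(C)C)=CC(=O)COC | intermediate
9 | (1Z)-1-[2,5-bis(benzyloxy)-4-methoxyphenyl]-2,6-dimethoxy-3,5-bis[(trimethylsilyl)oxy]hexa-1,3,5-triene (geometry of the two new C=C bonds undefined) | CO/C(=C\c1cc(OCc2ccccc2)c(OC)cc1OCc1ccccc1)C(O[Si](C)(C)C)=CC(O[Si](C)(C)C)=COC | intermediate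
10 | dimethyl 2-methoxymalonate | COC(C(=O)OC)C(=O)OC | starting material
11 | potassium 2,3-dimethoxy-3-oxopropanoate | COC(C(=O)OC)C(=O)[O-].[K+] | intermediate
12 | methyl 3-chloro-2-methoxy-3-oxopropanoate (racemic) | COC(C(=O)OC)C(Cl)=O | intermediate
13 | methyl (8Z)-9-[2,5-bis(benzyloxy)-4-methoxyphenyl]-2,4,8-trimethoxy-3,5-dioxo-7-[(trimethylsilyl)oxy]nona-6,8-dienoate (stereoisomer mixture) | COC(=O)C(OC)C(=O)C(OC)C(=O)C=C(O[Si](C)(C)C)/C(OC)=C/c1cc(OCc2ccccc2)c(OC)cc1OCc1ccccc1 | intermediate
14 | methyl (8Z)-9-[2,5-bis(benzyloxy)-4-methoxyphenyl]-2,4,8-trimethoxy-3,5,7-trioxonon-8-enoate (diastereomer and tautomer mixture) | COC(=O)C(OC)C(=O)C(OC)C(=O)CC(=O)/C(OC)=C/c1cc(OCc2ccccc2)c(OC)cc1OCc1ccccc1 | intermediate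
15 | (2Z)-3-[2,5-bis(benzyloxy)-4-methoxyphenyl]-2-methoxy-1-(2,4,6-trihydroxy-3,5-dimethoxyphenyl)prop-2-en-1-one | CO/C(C(=O)c1c(O)c(OC)c(O)c(OC)c1O)=C\c1cc(OCc2ccccc2)c(OC)cc1OCc1ccccc1 | intermediate
16 | 2-[2,5-bis(benzyloxy)-4-methoxyphenyl]-5,7-dihydroxy-3,6,8-trimethoxy-2,3-dihydro-4H-chromen-4-one (racemic; both centres removed in the same step) | COc1cc(OCc2ccccc2)c(C2Oc3c(OC)c(O)c(OC)c(O)c3C(=O)C2OC)cc1OCc1ccccc1 | intermediate
17 | 2-[2,5-bis(benzyloxy)-4-methoxyphenyl]-5,7-dihydroxy-3,6,8-trimethoxy-4H-chromen-4-one | COc1cc(OCc2ccccc2)c(-c2oc3c(OC)c(O)c(OC)c(O)c3c(=O)c2OC)cc1OCc1ccccc1 | intermediate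
18 | 5,7,2′,5′-tetrahydroxy-3,6,8,4′-tetramethoxyflavone [2-(2,5-dihydroxy-4-methoxyphenyl)-5,7-dihydroxy-3,6,8-trimethoxy-4H-chromen-4-one] | COc1cc(O)c(-c2oc3c(OC)c(O)c(OC)c(O)c3c(=O)c2OC)cc1O | target

**Step count**

Total: 10 steps. Longest linear sequence: 8 steps (steps 1–5 and 8–10); steps 6–7 form the two-step side branch to 12.

**Steps most likely to fail**

Step 8 (Proposed new method). What may go wrong: acylation of 9 through oxygen or the central carbon instead of C6, hydrolysis of 9 by acid carried in with crude 12, or methoxide-induced retro-Claisen fragmentation of 14 outrunning ring closure. The fallback uses known polyanion chemistry, bringing in C7–C8 as a methoxyacetyl unit and C8a as carbon dioxide. It sets out from 7: the dianion of 7 (LDA, THF, −78 °C) is acylated at C6 by N,2-dimethoxy-N-methylacetamide to give the triketone (7Z)-8-[2,5-bis(benzyloxy)-4-methoxyphenyl]-1,3,7-trimethoxyoct-7-ene-2,4,6-trione F1. The trianion of F1 (LDA, THF, −78 → 0 °C) is carboxylated at its terminal methoxy-bearing carbon with CO2 to give the triketo acid (8Z)-9-[2,5-bis(benzyloxy)-4-methoxyphenyl]-2,4,8-trimethoxy-3,5,7-trioxonon-8-enoic acid F2, which is esterified cold with diazomethane. The sequence comes back to the route at 14, which is closed to 15 by the magnesium methoxide stage of step 8.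

Step 9. What may go wrong: electrophilic iodination of the electron-rich ring B or oxidation of the free phloroglucinol ring competing with dehydrogenation, or the reaction stalling after oxa-Michael closure. The fallback separates ring closure from oxidation and masks the ring-A phenols. It sets out from 15, which is isomerised with NaOAc in refluxing EtOH to flavanone 16, now isolated. Acetylation (Ac2O, pyridine, DMAP) gives 2-[2,5-bis(benzyloxy)-4-methoxyphenyl]-3,6,8-trimethoxy-4-oxo-3,4-dihydro-2H-chromene-5,7-diyl diacetate F3. Dehydrogenation with DDQ in refluxing dioxane gives 2-[2,5-bis(benzyloxy)-4-methoxyphenyl]-3,6,8-trimethoxy-4-oxo-4H-chromene-5,7-diyl diacetate F4. Methanolysis of the acetates (K2CO3, MeOH, rt, Ar) comes back to the route at 17.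

Step 4. What may go wrong: acylation of methoxyacetone at its methoxy-bearing carbon, or self-condensation of the ketone leaving 5 unconsumed. The fallback fixes the regiochemistry by making the ketone the C4 partner. It sets out from 5, which is converted with MeNH(OMe)·HCl and i-PrMgCl (THF, −20 °C) into the N-methoxy-N-methylamide (2Z)-3-[2,5-bis(benzyloxy)-4-methoxyphenyl]-N,2-dimethoxy-N-methylprop-2-enamide F5. MeMgBr (THF, 0 °C) gives the methyl ketone (3Z)-4-[2,5-bis(benzyloxy)-4-methoxyphenyl]-3-methoxybut-3-en-2-one F6, whose only enolisable carbon is the methyl group. Its lithium enolate (LiHMDS, THF, −78 °C) is acylated by methyl methoxyacetate, and the sequence comes back to the route at 7.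

**Further compounds**

F1 | step 8 | (7Z)-8-[2,5-bis(benzyloxy)-4-methoxyphenyl]-1,3,7-trimethoxyoct-7-ene-2,4,6-trione | COCC(=O)C(OC)C(=O)CC(=O)/C(OC)=C/c1cc(OCc2ccccc2)c(OC)cc1OCc1ccccc1
F2 | step 8 | (8Z)-9-[2,5-bis(benzyloxy)-4-methoxyphenyl]-2,4,8-trimethoxy-3,5,7-trioxonon-8-enoic acid | OC(=O)C(OC)C(=O)C(OC)C(=O)CC(=O)/C(OC)=C/c1cc(OCc2ccccc2)c(OC)cc1OCc1ccccc1
F3 | step 9 | 2-[2,5-bis(benzyloxy)-4-methoxyphenyl]-3,6,8-trimethoxy-4-oxo-3,4-dihydro-2H-chromene-5,7-diyl diacetate (racemic) | COc1cc(OCc2ccccc2)c(C2Oc3c(OC)c(OC(C)=O)c(OC)c(OC(C)=O)c3C(=O)C2OC)cc1OCc1ccccc1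
F4 | step 9 | 2-[2,5-bis(benzyloxy)-4-methoxyphenyl]-3,6,8-trimethoxy-4-oxo-4H-chromene-5,7-diyl diacetate | COc1cc(OCc2ccccc2)c(-c2oc3c(OC)c(OC(C)=O)c(OC)c(OC(C)=O)c3c(=O)c2OC)cc1OCc1ccccc1
F5 | step 4 | (2Z)-3-[2,5-bis(benzyloxy)-4-methoxyphenyl]-N,2-dimethoxy-N-methylprop-2-enamide | CO/C(C(=O)N(C)OC)=C\c1cc(OCc2ccccc2)c(OC)cc1OCc1ccccc1
F6 | step 4 | (3Z)-4-[2,5-bis(benzyloxy)-4-methoxyphenyl]-3-methoxybut-3-en-2-one | CO/C(C(C)=O)=C\c1cc(OCc2ccccc2)c(OC)cc1OCc1ccccc1
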